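The numbers in the tables were generated by integration with constants of no real substance; the scatter is artificial.

From 30.0 s on, Saturday's readings held level within their scatter, at a mean of 22.1 %, and from 50.0 s on Wednesday's readings averaged 39.0 %, with the last at 40.9 %, so I could not tell whether that run had reached its end. Both flasks still held starting material, so I took the coupling partner as the limiting reagent, split between the starting material and itself.

| setting | Saturday's | Wednesday's | oak | ash | maple |
|---|---|---|---|---|---|
| starting material | 0.75 mM | 0.25 mM | 0.50 mM | 0.50 mM | 0.50 mM |
| coupling partner | 0.25 mM | 0.25 mM | 0.250 mM | 1.00 mM | 2.00 mM |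
| remark | run made earlier | run made earlier |  |  |  |
| time |  |  | 4.0 min | 4.0 min | 4.0 min |

| Saturday's: time / s | Saturday's: single product / % | Wednesday's: time / s | Wednesday's: single product / % |
|---|---|---|---|
| 10.0 | 18.3 | 10.0 | 21.6 |
| 15.0 | 22.1 | 15.0 | 25.1 |
| 30.0 | 21.1 | 30.0 | 33.1 |
| 50.0 | 23.4 | 50.0 | 38.8 |
| 60.0 | 22.1 | 60.0 | 37.4 |
| 80.0 | 21.6 | 80.0 | 40.9 |

(scatter of a reading: 1 percentage point)

- amounts and yields of single product count crystals too
- given per volume of solution although it is solid: crystals
- candidate steps: starting material + coupling partner -> single product + by-product; coupling partner + single product -> bis adduct + by-product; crystals <-> single product; 2 coupling partner -> self-condensation product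

* how much single product is there at the end, in percent of the starting material charged: for each flask in turn (oak, ash, maple)

I called that split the waste ratio w: twice the rate constant of self-condensation over that of the coupling step. At equal concentrations it is the partner lost to itself per partner used on starting material. Leaving out the bis adduct and integrating to the end of the partner, with b the partner charged per starting material charged, I had the yield Y:

Y = 1 − [1 + (w − 1) b]^(−1/(w − 1))

The zero of the scale is w = 0, where Y = b: 33.3 % for Saturday and 100 % for Wednesday. Both readings fall short of it, so each run gives w on its own. I bracketed each between w = 3 and w = 4: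

Saturday: 22.5 % to 20.6 %, so w = 3.26

Wednesday: 42.3 % to 37.0 %, so w = 3.61

The two ways part by 0.350. Wednesday's bracket is wider than Saturday's, so a scatter of 1 percentage point blurs Saturday's value more; but if Wednesday's mean lay below that run's end, its w came out too high. I accepted the gap. I took the mean, w = 3.44. Each new flask runs 4.0 min, longer than the last reading of Wednesday's run at 80.0 s, so I reckoned end states:

oak 27.9 %, ash 51.7 %, maple 62.3 %

The forecast gave 28 %, 51 % and 60 %, holding that “selectivity improves with high starting material and low partner”.

The simulation gave 28.5 %, 53.1 % and 63.7 %.

    starting material + coupling partner → single product + by-product (k = 210 M⁻¹ s⁻¹)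
    coupling partner + single product → bis adduct + by-product (k = 52.0 M⁻¹ s⁻¹)
    crystals ⇌ single product, rate k3*(cs3 - [single product]) while solid is left; crystals form when [single product] > cs3 (solubility = 0.00650 mM, k = 1.70 s⁻¹)
    2 coupling partner → self-condensation product (k = 330 M⁻¹ s⁻¹)

With w = 3.44, I had 27.9 % for oak, which gave 28.5 % with the bis adduct at 0.182 % of the charge. On maple the same w gave 62.3 % against 63.7 %, with bis adduct at 1.22 %. The proof that w is the right quantity is ash with the self-condensation step taken away. Its single product then rises from 53.1 % to 90.2 %, which makes that step the main reason for 79 % of what is missing.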